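The runs are calculated with made-up constants; scatter was added.

The easy step comes first: one Z takes one L and one Q, so the south run, with Q as limiting reagent at 0.120 M against 0.240 M of L, has room for Z up to its ceiling, the charge of the limiting reagent as a share of the L charged: 50.0%.

common to all: E 0.00400 M

|  | L | Q | time |
|---|---|---|---|
| south-east | 0.0800 M | 0.120 M |  |
| west | 0.0320 M | 0.0720 M |  |
| east | 0.120 M | 0.120 M |  |
| north | 0.0800 M | 0.180 M |  |
| south | 0.240 M | 0.120 M | 140 s |

| south-east run: time / s | south-east run: [Z] / M | west run: time / s | west run: [Z] / M | east run: time / s | east run: [Z] / M | north run: time / s | north run: [Z] / M |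
|---|---|---|---|---|---|---|---|
| 8.0 | 0.0024 | 8.0 | 0.0026 | 8.0 | 0.0026 | 8.0 | 0.0030 |
| 24 | 0.0076 | 24 | 0.0026 | 24 | 0.0113 | 24 | 0.0091 |
| 46 | 0.0187 | 46 | 0.0056 | 46 | 0.0286 | 46 | 0.0249 |
| 73 | 0.0336 | 73 | 0.0097 | 73 | 0.0525 | 73 | 0.0508 |
| 100 | 0.0488 | 100 | 0.0121 | 100 | 0.0739 | 100 | 0.0690 |
| 140 | 0.0647 | 140 | 0.0175 | 140 | 0.0909 | 140 | 0.0783 |

(standard deviation of a reading: 6 × 10⁻⁴ M)

1. how the opening rate goes with [Q] round the charge of the south-east run: the exponent of the rate at two percent of L gone to Z
2. how the opening rate goes with [L] round the charge of the south-east run: the exponent of the rate at two percent of L gone to Z (one fixed amount of Z, the same in the runs compared)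
3. the west run starts with 0.0480 M less of L and of Q than the south-east run, and with no Z. Compared where both hold the same amount of L, once fifteen percent of what the west run was charged with has turned into Z, is the west run faster, slower or alike (within a tenth)?
4. Z in the south run at 140 s, as a share of the L charged

- Overall: L + Q -> Z, with E as catalyst.
- Constant volume, constant temperature.
- Readings of a species count what is bound in complexes too.
- An order is taken over about fifteen percent of the charge, up and down.

So we reckon the south run as its ceiling less a small correction, the unspent share: the part of the limiting charge not yet turned into Z. Among the runs so far, the north run serves as a mirror of the south run. There L is the limiting reagent, the other charge is 2.25 times as large (in the south run 2.00 times), and its reading at 140 s leaves an unspent share of 2.13%. Borrowing that share, we expect 48.9% of the L charged in the south run.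

The forecast gives exponents of 0.8 in Q and 0.5 in L, calls the west run slower, and puts the south run at 47.5%, “with Q nearly exhausted”. That is lower than our figure.

The flask gives exponents of 0.30 in Q and 0.68 in L, the west run slower, and the south run at 49.4%.

    E + Q ⇌ EQ, settled at all times (45.30 /M)
    EQ + L → Z + E (1.760 /M/s)
    L + Q + Z → 2 Z (5.850 /M²/s)
    2 L ⇌ L2, settled at all times (12.60 /M)

The south run ends 0.60 percentage points under its ceiling of 50.0%, an unspent share of 1.27% of its Q, against the 2.13% we borrowed from the north run. It gets that close because of the step in which Z helps turn L and Q into more Z. The simulated south run without that step holds 23.9% of the L charged at 140 s, under the same ceiling, so its unspent share is 52.2%.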